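**Strategy.** The central ring is cut at C3–aryl/C4–O and at C6–aryl/C1–O. In this ring each aryl carbon (C3, C6) lies next to the oxygen-bearing carbon that ends up esterified (C4, C1), so both vicinal pairs map onto arynes. In one flask, an excess of a para-benzyloxyaryl Grignard reagent takes a tetrabromohydroquinone dibenzyl ether through two aryne carbomagnesiations. A borate–peroxide quench then turns the two C–Mg bonds into the C1 and C4 hydroxyls. The ether oxygens of the precursor become the C2 and C5 hydroxyls. The two free phenols are then acylated in turn, and five benzyl ethers are removed together at the end.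

Key step: step 4

Remark on the chemistry: central-ring locants are C1 (3-hydroxybutanoyloxy), C2 (OH), C3 (4-hydroxyphenyl), C4 (3-phenylpropanoyloxy), C5 (OH), C6 (4-hydroxyphenyl). The single stereocentre is (S) and is bought in with methyl (S)-3-hydroxybutanoate; no step breaks a bond at that carbon.

Design choices:
- All five oxygens that end as free hydroxyls carry benzyl groups, so one neutral hydrogenolysis finishes the synthesis. The C2/C5 benzyl ethers also prevent acyl migration during both acylations.
- The key step consumes four molecules of the Grignard reagent per molecule of tetrabromide: two for the bromine–magnesium exchanges and two that are built into the product. Six equivalents are charged.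
- The key step ends with a dithionite wash, because its product is an electron-rich hydroquinone that excess peroxide or air would oxidise to the quinone.
- The cheap acyl group goes on first in the statistical mono-acylation. The chiral acid is then coupled directly by carbodiimide, which avoids a separate acid chloride step.
- Compounds 11 and 18 are hydroquinones and should be handled under argon.

**Step 1**
Reactants: 1 bromanil
Product: 2 tetrabromohydroquinone
Conditions: Na2S2O4, EtOAc/H2O, rt
Reagents that add atoms: none
Why: Dithionite reduction of a halogenated p-quinone to its hydroquinone is fast in a two-phase system and leaves the C–Br bonds untouched.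

**Step 2**
Reactants: 2 tetrabromohydroquinone
Product: 3 1,4-bis(benzyloxy)-2,3,5,6-tetrabromobenzene
Conditions: BnBr (2.5 equiv), K2CO3, DMF, 60 °C, argon
Reagents that add atoms: benzyl bromide, BrCc1ccccc1
Why: Williamson ether synthesis; the tetrabromo phenol is acidic enough for K2CO3, both phenoxides O-alkylate cleanly with a benzylic bromide, and argon keeps the dianion from being re-oxidised.

**Step 3**
Reactants: 4 1-(benzyloxy)-4-bromobenzene
Product: 5 4-(benzyloxy)phenylmagnesium bromide (THF solution, titrated and used directly)
Conditions: Mg turnings, I2 (cat.), THF, reflux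
Reagents that add atoms: magnesium, [Mg]
Why: Grignard formation by direct magnesium insertion into an aryl bromide; the benzyl ether is inert to arylmagnesium halides.

**Step 4**
Reactants: 3 1,4-bis(benzyloxy)-2,3,5,6-tetrabromobenzene; 5 4-(benzyloxy)phenylmagnesium bromide (two molecules are built into the product; the second one is entered again on the reagent line)
Product: 11 2,5-bis(benzyloxy)-3,6-bis[4-(benzyloxy)phenyl]benzene-1,4-diol, via first aryne 6 (not isolated), via mono-Grignard reagent 7 (not isolated), via second aryne 8 (not isolated), via di-Grignard reagent 9 (not isolated), via bis(dimethyl boronate) 10 (not isolated)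
Conditions: 3 (1 equiv) added to 5 (6 equiv), THF, rt then reflux; B(OMe)3 (10 equiv), −78 °C to rt; AcOH, 30% H2O2, 0 °C to rt; aq. Na2S2O4 wash
Reagents that add atoms: 4-(benzyloxy)phenylmagnesium bromide, Br[Mg]c1ccc(OCc2ccccc2)cc1; hydrogen peroxide, OO
Why: Bromine–magnesium exchange by one molecule of 5 (released as aryl bromide 4) and loss of MgBr2 give aryne 6, which a second molecule of 5 carbomagnesiates to 7; the same exchange–elimination on the remaining dibromo edge gives aryne 8, which takes a further molecule of 5 to give di-Grignard 9, so four molecules of 5 are consumed and two of them supply the aryl groups of the product. B(OMe)3 then traps both C–Mg bonds as 10, and H2O2 in AcOH moves each aryl carbon from boron to oxygen, each of two peroxide molecules giving up one oxygen atom, to deliver the two phenols after hydrolysis. The closest known reaction type is the tandem aryne route from tetra- and hexahaloarenes with aryl Grignard reagents to p-terphenyl di-Grignard reagents, joined to the classical Grignard–borate–peroxide phenol synthesis. No ring closes and no stereocentre is formed. The step needs the second aryl group at C6, para to the first: aryne 6 has the same benzyloxy neighbour on both sides, so the first addition is degenerate, and in aryne 8 attack at C6 places the new carbanionic carbon C1 para to the existing C4–Mg bond, as far from that negative charge as possible. The dithionite wash destroys residual peroxide and returns any quinone formed by over-oxidation to hydroquinone 11.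

**Step 5**
Reactants: 12 methyl (S)-3-hydroxybutanoate
Product: 13 methyl (S)-3-(benzyloxy)butanoate
Conditions: BnOC(=NH)CCl3 (1.5 equiv), TfOH (cat.), CH2Cl2/cyclohexane, 0 °C to rt
Reagents that add atoms: benzyl 2,2,2-trichloroacetimidate, N=C(OCc1ccccc1)C(Cl)(Cl)Cl
Why: Acid-catalysed O-benzylation with the trichloroacetimidate avoids the basic conditions that could cause β-elimination, and since the C3–O bond is never broken the (S) configuration is retained.

**Step 6**
Reactants: 13 methyl (S)-3-(benzyloxy)butanoate
Product: 14 (S)-3-(benzyloxy)butanoic acid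
Conditions: LiOH·H2O, THF/H2O, 0 °C to rt; then aq. HCl
Reagents that add atoms: lithium hydroxide, [Li+].[OH-]
Why: Ester saponification under mild conditions; the stereocentre is not alpha to the carbonyl, so it cannot epimerise, and benzyloxide is too poor a leaving group to eliminate at this temperature.

**Step 7**
Reactants: 11 2,5-bis(benzyloxy)-3,6-bis[4-(benzyloxy)phenyl]benzene-1,4-diol; 15 3-phenylpropanoyl chloride
Product: 16 2,5-bis(benzyloxy)-3,6-bis[4-(benzyloxy)phenyl]-4-hydroxyphenyl 3-phenylpropanoate
Conditions: 15 (0.9 equiv, slow addition), pyridine, DMAP (cat.), CH2Cl2, −20 to 0 °C, argon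
Reagents that add atoms: none
Why: DMAP-catalysed acylation of a phenol by an acid chloride; with the acid chloride limiting and added slowly, the two equivalent para-related phenols should give the mono-ester as the main product of a statistical distribution, and unreacted 11 and any bis-ester (after methanolysis back to 11) are recycled.

**Step 8**
Reactants: 16 2,5-bis(benzyloxy)-3,6-bis[4-(benzyloxy)phenyl]-4-hydroxyphenyl 3-phenylpropanoate; 14 (S)-3-(benzyloxy)butanoic acid
Product: 17 2,5-bis(benzyloxy)-3,6-bis[4-(benzyloxy)phenyl]-4-[(3-phenylpropanoyl)oxy]phenyl (3S)-3-(benzyloxy)butanoate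
Conditions: 14 (1.5 equiv), DCC, DMAP (cat.), CH2Cl2, 0 °C to rt
Reagents that add atoms: none
Why: Steglich esterification (carbodiimide activation with DMAP as acyl-transfer catalyst) acylates the remaining hindered phenol; both neighbouring oxygens are benzyl ethers, so the first ester has nowhere to migrate, and the remote stereocentre is not involved.

**Step 9**
Reactants: 17 2,5-bis(benzyloxy)-3,6-bis[4-(benzyloxy)phenyl]-4-[(3-phenylpropanoyl)oxy]phenyl (3S)-3-(benzyloxy)butanoate
Product: 18 2,5-dihydroxy-3,6-bis(4-hydroxyphenyl)-4-[(3-phenylpropanoyl)oxy]phenyl (3S)-3-hydroxybutanoate (target)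
Conditions: H2 (1 atm), Pd/C (10%), EtOAc/THF, rt; filtration under argon
Reagents that add atoms: none
Why: Catalytic hydrogenolysis cleaves the four aryl benzyl ethers and the one alkyl benzyl ether while aryl esters, saturated chains and the (S)-carbinol are inert, and the neutral, aprotic, alcohol-free medium should keep the acyl groups from moving to the newly freed C2 and C5 hydroxyls.

**Compound list**
1 | bromanil (2,3,5,6-tetrabromo-1,4-benzoquinone) | O=C1C(Br)=C(Br)C(=O)C(Br)=C1Br | starting material
2 | tetrabromohydroquinone (2,3,5,6-tetrabromobenzene-1,4-diol) | Oc1c(Br)c(Br)c(O)c(Br)c1Br | intermediate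
3 | 1,4-bis(benzyloxy)-2,3,5,6-tetrabromobenzene | Brc1c(Br)c(OCc2ccccc2)c(Br)c(Br)c1OCc1ccccc1 | intermediate
4 | 1-(benzyloxy)-4-bromobenzene | Brc1ccc(OCc2ccccc2)cc1 | starting material
5 | 4-(benzyloxy)phenylmagnesium bromide | Br[Mg]c1ccc(OCc2ccccc2)cc1 | intermediate
6 | 3,6-bis(benzyloxy)-4,5-dibromobenzyne (first aryne) | BrC1=C(OCc2ccccc2)C#CC(OCc2ccccc2)=C1Br | intermediate
7 | [2,5-bis(benzyloxy)-6-[4-(benzyloxy)phenyl]-3,4-dibromophenyl]magnesium bromide (mono-Grignard reagent) | Br[Mg]c1c(OCc2ccccc2)c(Br)c(Br)c(OCc2ccccc2)c1-c1ccc(OCc2ccccc2)cc1 | intermediate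
8 | [2,5-bis(benzyloxy)-6-[4-(benzyloxy)phenyl]-3,4-didehydrophenyl]magnesium bromide (second aryne) | Br[Mg]C1=C(OCc2ccccc2)C#CC(OCc2ccccc2)=C1c1ccc(OCc2ccccc2)cc1 | intermediate
9 | [2,5-bis(benzyloxy)-3,6-bis[4-(benzyloxy)phenyl]-1,4-phenylene]bis(magnesium bromide) (di-Grignard reagent) | Br[Mg]c1c(OCc2ccccc2)c(-c2ccc(OCc3ccccc3)cc2)c([Mg]Br)c(OCc2ccccc2)c1-c1ccc(OCc2ccccc2)cc1 | intermediate
10 | tetramethyl [2,5-bis(benzyloxy)-3,6-bis[4-(benzyloxy)phenyl]-1,4-phenylene]diboronate | COB(OC)c1c(OCc2ccccc2)c(-c2ccc(OCc3ccccc3)cc2)c(B(OC)OC)c(OCc2ccccc2)c1-c1ccc(OCc2ccccc2)cc1 | intermediate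
11 | 2,5-bis(benzyloxy)-3,6-bis[4-(benzyloxy)phenyl]benzene-1,4-diol | Oc1c(OCc2ccccc2)c(-c2ccc(OCc3ccccc3)cc2)c(O)c(OCc2ccccc2)c1-c1ccc(OCc2ccccc2)cc1 | intermediate
12 | methyl (S)-3-hydroxybutanoate | C[C@H](O)CC(=O)OC | starting material
13 | methyl (S)-3-(benzyloxy)butanoate | C[C@H](OCc1ccccc1)CC(=O)OC | intermediate
14 | (S)-3-(benzyloxy)butanoic acid | C[C@H](OCc1ccccc1)CC(=O)O | intermediate
15 | 3-phenylpropanoyl chloride | O=C(Cl)CCc1ccccc1 | starting material
16 | 2,5-bis(benzyloxy)-3,6-bis[4-(benzyloxy)phenyl]-4-hydroxyphenyl 3-phenylpropanoate | O=C(CCc1ccccc1)Oc1c(OCc2ccccc2)c(-c2ccc(OCc3ccccc3)cc2)c(O)c(OCc2ccccc2)c1-c1ccc(OCc2ccccc2)cc1 | intermediate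
17 | 2,5-bis(benzyloxy)-3,6-bis[4-(benzyloxy)phenyl]-4-[(3-phenylpropanoyl)oxy]phenyl (3S)-3-(benzyloxy)butanoate | C[C@H](OCc1ccccc1)CC(=O)Oc1c(OCc2ccccc2)c(-c2ccc(OCc3ccccc3)cc2)c(OC(=O)CCc2ccccc2)c(OCc2ccccc2)c1-c1ccc(OCc2ccccc2)cc1 | intermediate
18 | 2,5-dihydroxy-3,6-bis(4-hydroxyphenyl)-4-[(3-phenylpropanoyl)oxy]phenyl (3S)-3-hydroxybutanoate | C[C@H](O)CC(=O)Oc1c(O)c(-c2ccc(O)cc2)c(OC(=O)CCc2ccccc2)c(O)c1-c1ccc(O)cc1 | target

**Step count.** Total: 9 steps. Longest linear sequence: 6 steps (1, 2, 4, 7, 8, 9).

**Steps most likely to fail**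

Step 4. Several processes could erode it:
- the second bromine–magnesium exchange may stall at the mono-arylated stage, because the ring then already carries a C–Mg bond;
- the second aryl group may add in the wrong orientation and give a meta-terphenyl;
- a C–Mg or C–B bond may be protonated in place of being oxygenated;
- the hydroquinone may be over-oxidised.

The fallback sets out from 1 and replaces aryne chemistry by cross-coupling. Bromanil 1 and NaOBn (BnOH, NaH, THF, 0 °C) should undergo the usual 2,5-selective addition–elimination to give 2,5-bis(benzyloxy)-3,6-dibromo-1,4-benzoquinone F1. Reduction with Na2S2O4 gives 2,5-bis(benzyloxy)-3,6-dibromobenzene-1,4-diol F2, and MOMCl with iPr2NEt protects both hydroxyls as 1,4-bis(benzyloxy)-2,5-dibromo-3,6-bis(methoxymethoxy)benzene F3. A double Suzuki–Miyaura coupling with commercial 4-(benzyloxy)phenylboronic acid (Pd(OAc)2, SPhos, K3PO4, toluene/H2O, 100 °C) gives 1,4-bis(benzyloxy)-2,5-bis[4-(benzyloxy)phenyl]-3,6-bis(methoxymethoxy)benzene F4. HCl in MeOH/THF removes the two acetals without touching the benzyl ethers, and the route is rejoined at 11.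

Step 7. The two phenols are equivalent, so acylation may not discriminate between them, giving over-acylation together with unreacted diol. The fallback sets out from 11 and inverts the logic. Exhaustive acylation with an excess of 15 (pyridine, DMAP) gives 2,5-bis(benzyloxy)-3,6-bis[4-(benzyloxy)phenyl]-1,4-phenylene bis(3-phenylpropanoate) F5. One ester is then cleaved with one equivalent of pyrrolidine in THF at 0 °C. Once the first phenol is freed, its electron release makes the remaining aryl ester a poorer acyl donor, so the aminolysis should slow markedly at the mono-ester stage, and the route is rejoined at 16.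

Step 9. Three processes are of concern: acyl migration from O1 or O4 to the neighbouring hydroxyl as soon as it is unveiled, sluggish cleavage of the two hindered central benzyl ethers, and air oxidation of the free hydroquinone on the catalyst during filtration. The fallback sets out from 17 and avoids the metal surface altogether. Lewis-acid debenzylation with BCl3 and pentamethylbenzene as cation scavenger (CH2Cl2, −78 °C, quench with MeOH/CHCl3 at low temperature) removes all five benzyl groups under non-basic, non-reductive conditions and arrives directly at 18.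

**Further compounds**
F1 | step 4 | 2,5-bis(benzyloxy)-3,6-dibromo-1,4-benzoquinone | O=C1C(Br)=C(OCc2ccccc2)C(=O)C(Br)=C1OCc1ccccc1
F2 | step 4 | 2,5-bis(benzyloxy)-3,6-dibromobenzene-1,4-diol | Oc1c(Br)c(OCc2ccccc2)c(O)c(Br)c1OCc1ccccc1
F3 | step 4 | 1,4-bis(benzyloxy)-2,5-dibromo-3,6-bis(methoxymethoxy)benzene | COCOc1c(Br)c(OCc2ccccc2)c(OCOC)c(Br)c1OCc1ccccc1
F4 | step 4 | 1,4-bis(benzyloxy)-2,5-bis[4-(benzyloxy)phenyl]-3,6-bis(methoxymethoxy)benzene | COCOc1c(-c2ccc(OCc3ccccc3)cc2)c(OCc2ccccc2)c(OCOC)c(-c2ccc(OCc3ccccc3)cc2)c1OCc1ccccc1
F5 | step 7 | 2,5-bis(benzyloxy)-3,6-bis[4-(benzyloxy)phenyl]-1,4-phenylene bis(3-phenylpropanoate) | O=C(CCc1ccccc1)Oc1c(OCc2ccccc2)c(-c2ccc(OCc3ccccc3)cc2)c(OC(=O)CCc2ccccc2)c(OCc2ccccc2)c1-c1ccc(OCc2ccccc2)cc1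
F0 | step 9 | none | none
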